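## Retrosynthetic overview
1. Target 40 comes from global hydrogenolysis of tetrabenzyl compound 39. Compound 39 comes from a Suzuki–Miyaura C6–C6′ coupling of iodide 34 (open-chain half) with boronate 38 (lactone half).
2. Each pyranone ring closes by an intramolecular 6-endo oxa-Michael addition of a freshly unmasked phenol onto an aroylacrylate (33→34, 36→37). This step creates the quaternary C2.
3. Both enones come from Wittig olefination of one ylide 31 (from 2′,6′-dihydroxyacetophenone) with the α-keto esters 16 and 23.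
4. Keto esters 16 and 23 come from bromoalkyne/KMnO4 oxidation. Both derive from one Brown syn-crotylation product 7, which sets the C–O/C–Me stereodiad.
5. Ring order: γ-lactone (step 9), then the pyranone of each half (steps 18 and 20), then the biaryl bond (step 22).

Assumption: the 6,6′-biaryl axis has only one OH and one H ortho on each ring and the SMILES gives no axial descriptor, so it rotates freely and no axial control is planned.

## Route

Step 1
Reactants: 1 cis-but-2-ene; 2 3-(trimethylsilyl)prop-2-ynal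
Product: 7 (3R,4S)-4-methyl-1-(trimethylsilyl)hex-5-en-1-yn-3-ol, via (Z)-crotylpotassium 3 (not isolated), via potassium (Z)-crotyl(methoxy)diisopinocampheylborate 4 (not isolated), via (Z)-crotyldiisopinocampheylborane 5 (not isolated), via diisopinocampheylborinate of the adduct 6 (not isolated)
Conditions: n-BuLi, KOt-Bu, THF, −78 to −45 °C; (+)-Ipc2BOMe [from (−)-α-pinene], −78 °C; BF3·OEt2, then 2, −78 °C; HOCH2CH2NH2, rt
Reagents that add atoms: none
Why: Brown asymmetric crotylboration through a closed Zimmerman–Traxler chair, in which the Z-crotyl geometry gives the syn diad and the Ipc groups from (−)-α-pinene direct attack to the Re face of the alkynal, setting 3R,4S.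

Step 2
Reactants: 7 syn-homoallylic alcohol
Product: 8 [(3R,4S)-3-(benzyloxy)-4-methylhex-5-en-1-yn-1-yl]trimethylsilane
Conditions: BnOC(=NH)CCl3, TfOH (5 mol %), CH2Cl2/cyclohexane, 0 °C to rt
Reagents that add atoms: benzyl 2,2,2-trichloroacetimidate, N=C(OCc1ccccc1)C(Cl)(Cl)Cl
Why: Acid-catalysed trichloroacetimidate O-benzylation avoids the strong base that would cleave the alkynyl–Si bond and touches no stereocentre.

Step 3
Reactants: 8 benzyl ether
Product: 10 (3S,4R)-4-(benzyloxy)-3-methyl-6-(trimethylsilyl)hex-5-yn-1-ol, via B-alkyl-9-BBN adduct 9 (not isolated)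
Conditions: 9-BBN, THF, 0 °C to rt; 30 % H2O2, aq NaOAc, 0 °C
Reagents that add atoms: hydrogen peroxide, OO
Why: Brown hydroboration–oxidation, in which bulky 9-BBN adds anti-Markovnikov to the monosubstituted alkene far faster than to the silyl-capped alkyne and the buffered peroxide spares the C–Si bond.

Step 4
Reactants: 10 primary alcohol
Product: 12 (3S,4R)-4-(benzyloxy)-3-methyl-6-(trimethylsilyl)hex-5-ynoic acid, via aldehyde 11 (not isolated)
Conditions: TEMPO (0.2 equiv), PhI(OAc)2 (2.5 equiv), MeCN/H2O 1:1, rt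
Reagents that add atoms: water, O
Why: TEMPO/PhI(OAc)2 oxidation takes the primary alcohol through the aldehyde hydrate to the acid under near-neutral conditions that leave ether, alkyne and both stereocentres untouched.

Step 5
Reactants: 12 acid
Product: 13 benzyl (3S,4R)-4-(benzyloxy)-3-methyl-6-(trimethylsilyl)hex-5-ynoate
Conditions: BnBr, KHCO3, DMF, rt
Reagents that add atoms: benzyl bromide, BrCc1ccccc1
Why: SN2 O-alkylation of the carboxylate with a weak base gives an ester that can later be removed by neutral hydrogenolysis.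

Step 6
Reactants: 13 TMS-alkyne
Product: 14 benzyl (3S,4R)-4-(benzyloxy)-6-bromo-3-methylhex-5-ynoate
Conditions: NBS, AgNO3 (0.2 equiv), acetone, rt, dark
Reagents that add atoms: N-bromosuccinimide, O=C1CCC(=O)N1Br
Why: Silver-catalysed bromodesilylation converts the alkynylsilane directly into the 1-bromoalkyne through a silver acetylide.

Step 7
Reactants: 14 bromoalkyne
Product: 16 6-benzyl 1-methyl (3R,4S)-3-(benzyloxy)-4-methyl-2-oxohexanedioate, via α-keto acyl bromide 15 (not isolated)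
Conditions: KMnO4, NaHCO3, MgSO4, MeOH/H2O 1:1, 0 °C
Reagents that add atoms: potassium permanganate, [K+].[O-][Mn](=O)(=O)=O; methanol, CO
Why: Permanganate oxidation of a 1-bromoalkyne gives the α-keto acyl bromide, which methanol traps as the α-keto ester, and the buffered cold medium does not enolise the α-alkoxy stereocentre.

Step 8
Reactants: 7 syn-homoallylic alcohol
Product: 18 (3S,4R)-3-methyl-6-(trimethylsilyl)hex-5-yne-1,4-diol, via bis(9-BBN) adduct 17 (not isolated)
Conditions: 9-BBN (2.5 equiv), THF, 0 °C to rt; 30 % H2O2, aq NaOAc, 0 °C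
Reagents that add atoms: hydrogen peroxide, OO
Why: Brown hydroboration–oxidation as in step 3, with one extra equivalent of borane consumed by the free hydroxyl.

Step 9
Reactants: 18 1,4-diol
Product: 20 (4S,5R)-4-methyl-5-[(trimethylsilyl)ethynyl]oxolan-2-one, via lactol 19 (not isolated)
Conditions: TEMPO (0.2 equiv), PhI(OAc)2 (3 equiv), CH2Cl2, rt
Reagents that add atoms: none
Why: TEMPO/PhI(OAc)2 oxidative lactonisation oxidises the unhindered primary alcohol first, the aldehyde closes to the lactol and this is oxidised on, fixing the syn diad as the cis-4,5-disubstituted γ-lactone.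

Step 10
Reactants: 20 TMS-alkynyl lactone
Product: 21 (4S,5R)-5-(bromoethynyl)-4-methyloxolan-2-one
Conditions: NBS, AgNO3 (0.2 equiv), acetone, rt, dark
Reagents that add atoms: N-bromosuccinimide, O=C1CCC(=O)N1Br
Why: Silver-catalysed bromodesilylation as in step 6.

Step 11
Reactants: 21 bromoalkynyl lactone
Product: 23 methyl 2-[(2R,3S)-3-methyl-5-oxooxolan-2-yl]-2-oxoacetate, via α-keto acyl bromide 22 (not isolated)
Conditions: KMnO4, NaHCO3, MgSO4, MeOH/H2O 1:1, 0 °C, short contact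
Reagents that add atoms: potassium permanganate, [K+].[O-][Mn](=O)(=O)=O; methanol, CO
Why: Bromoalkyne-to-α-keto-ester permanganate oxidation as in step 7, kept cold and brief so that the cis-lactone carbinol centre is not epimerised.

Step 12
Reactants: 24 2′,6′-dihydroxyacetophenone
Product: 25 1-{2-hydroxy-6-[(4-methoxybenzyl)oxy]phenyl}ethan-1-one
Conditions: PMBCl (1.0 equiv), K2CO3, NaI (cat.), acetone, reflux
Reagents that add atoms: 4-methoxybenzyl chloride, COc1ccc(CCl)cc1
Why: Williamson monoetherification stops cleanly because the remaining OH is deactivated by chelation to the ketone.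

Step 13
Reactants: 25 mono-PMB ether
Product: 26 1-{2-hydroxy-3-iodo-6-[(4-methoxybenzyl)oxy]phenyl}ethan-1-one
Conditions: NIS (1.05 equiv), MeCN, 0 °C to rt, dark
Reagents that add atoms: N-iodosuccinimide, O=C1CCC(=O)N1I
Why: Electrophilic aromatic iodination goes to the open site ortho to the chelated OH and para to OPMB, because the other activated site is shielded by the PMB methylene that turns away from the acetyl group.

Step 14
Reactants: 26 iodophenol
Product: 27 1-{2-(benzyloxy)-3-iodo-6-[(4-methoxybenzyl)oxy]phenyl}ethan-1-one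
Conditions: BnBr, K2CO3, DMF, 50 °C
Reagents that add atoms: benzyl bromide, BrCc1ccccc1
Why: Williamson etherification masks the oxygen next to iodine (the future 5-OH) with a group orthogonal to PMB, so only the remote oxygen can cyclise later.

Step 15
Reactants: 27 differentially protected acetophenone
Product: 29 2-bromo-1-{2-(benzyloxy)-3-iodo-6-[(4-methoxybenzyl)oxy]phenyl}ethan-1-one, via trimethylsilyl enol ether 28 (not isolated)
Conditions: TMSOTf, Et3N, CH2Cl2, 0 °C; NBS, 0 °C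
Reagents that add atoms: N-bromosuccinimide, O=C1CCC(=O)N1Br
Why: Bromination of the preformed silyl enol ether is acid-free and site-specific, so neither the electron-rich rings nor the PMB ether is attacked.

Step 16
Reactants: 29 phenacyl bromide
Product: 31 1-{2-(benzyloxy)-3-iodo-6-[(4-methoxybenzyl)oxy]phenyl}-2-(triphenyl-λ5-phosphanylidene)ethan-1-one, via phosphonium bromide 30 (not isolated)
Conditions: PPh3, toluene, 60 °C; aq Na2CO3/CH2Cl2, rt
Reagents that add atoms: triphenylphosphine, c1ccc(cc1)P(c1ccccc1)c1ccccc1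
Why: SN2 quaternisation of PPh3 followed by deprotonation of the acidic phenacylphosphonium salt gives the shelf-stable acyl-stabilised ylide.

Step 17
Reactants: 31 ylide; 16 open-chain α-keto ester
Product: 32 6-benzyl 1-methyl (2E,3R,4S)-3-(benzyloxy)-2-(2-{2-(benzyloxy)-3-iodo-6-[(4-methoxybenzyl)oxy]phenyl}-2-oxoethylidene)-4-methylhexanedioate
Conditions: toluene, 90 °C, 24 h
Reagents that add atoms: none
Why: Wittig olefination of the activated keto group with a non-basic stabilised ylide leaves the α-alkoxy stereocentre intact and favours the E alkene with the two carbonyl groups trans.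

Step 18
Reactants: 32 PMB-protected enone
Product: 34 methyl (2S)-5-(benzyloxy)-2-[(1R,2S)-1,4-bis(benzyloxy)-2-methyl-4-oxobutyl]-6-iodo-4-oxochromane-2-carboxylate, via free phenol enone 33 (not isolated)
Conditions: TFA/CH2Cl2 1:10, anisole, 0 °C; evaporate with toluene; Et3N (0.3 equiv), CH2Cl2, −20 °C to rt; separate the 2R epimer and resubmit it
Reagents that add atoms: none
Why: After PMB acidolysis the phenol closes the pyranone by a 6-endo-trig intramolecular oxa-Michael addition β to the ketone (the stronger acceptor), with A1,3 strain holding the allylic C–H in the enone plane so that the phenoxide adds anti to the C–OBn bond (Felkin–Anh) and sets quaternary C2 as S.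

Step 19
Reactants: 31 ylide; 23 lactone α-keto ester
Product: 35 methyl (2E)-4-{2-(benzyloxy)-3-iodo-6-[(4-methoxybenzyl)oxy]phenyl}-2-[(2R,3S)-3-methyl-5-oxooxolan-2-yl]-4-oxobut-2-enoate
Conditions: toluene, 60 °C
Reagents that add atoms: none
Why: Wittig olefination as in step 17, run at lower temperature because the α-acyloxy keto ester is more electrophilic and its carbinol centre is more easily epimerised.

Step 20
Reactants: 35 PMB-protected enone
Product: 37 methyl (2S)-5-(benzyloxy)-6-iodo-2-[(2R,3S)-3-methyl-5-oxooxolan-2-yl]-4-oxochromane-2-carboxylate, via free phenol enone 36 (not isolated)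
Conditions: TFA/CH2Cl2 1:10, anisole, 0 °C; evaporate with toluene; Et3N (0.3 equiv), CH2Cl2, −20 °C to rt; separate the 2R epimer and resubmit it
Reagents that add atoms: none
Why: PMB acidolysis then 6-endo-trig intramolecular oxa-Michael addition, in which the phenoxide adds anti to the strongly σ*-accepting lactone C–O bond of the A1,3-locked rotamer and sets quaternary C2 as S.

Step 21
Reactants: 37 lactone iodide
Product: 38 methyl (2S)-5-(benzyloxy)-2-[(2R,3S)-3-methyl-5-oxooxolan-2-yl]-4-oxo-6-(4,4,5,5-tetramethyl-1,3,2-dioxaborolan-2-yl)chromane-2-carboxylate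
Conditions: PdCl2(dppf)·CH2Cl2 (5 mol %), B2pin2, KOAc, 1,4-dioxane, 80 °C
Reagents that add atoms: bis(pinacolato)diboron, CC1(C)OB(OC1(C)C)B1OC(C)(C)C(C)(C)O1
Why: Miyaura borylation of the aryl iodide uses only acetate as base, which is too weak to trigger retro-oxa-Michael opening or lactone cleavage.

Step 22
Reactants: 34 open-chain iodide; 38 lactone boronate
Product: 39 tetrabenzyl-protected 6,6′-bichromanone (5,5′-di-O-benzyl with side-chain benzyl ether plus benzyl ester on one half)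
Conditions: SPhos Pd G3 (5 mol %), K3PO4, THF/H2O 10:1, 40 °C
Reagents that add atoms: none
Why: Suzuki–Miyaura cross-coupling with a bulky biarylphosphine joins the two mono-ortho-alkoxy arenes at low temperature, creates no stereocentre, and is mild enough to keep C2, the lactone and the esters intact.

Step 23
Reactants: 39 tetrabenzyl compound
Product: 40 target, (3S,4R)-4-hydroxy-4-[(2S)-5-hydroxy-6-{(2S)-5-hydroxy-2-(methoxycarbonyl)-2-[(2R,3S)-3-methyl-5-oxooxolan-2-yl]-4-oxochroman-6-yl}-2-(methoxycarbonyl)-4-oxochroman-2-yl]-3-methylbutanoic acid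
Conditions: H2 (1 atm), Pd(OH)2/C, EtOAc, rt; filter, evaporate below 25 °C without acid
Reagents that add atoms: none
Why: Neutral catalytic hydrogenolysis removes two aryl benzyl ethers, the alkyl benzyl ether and the benzyl ester in one operation, so the γ-hydroxy acid is released without the acid or base that would lactonise it or open the pyranones.

## Compound list
1 | cis-but-2-ene | C/C=C\C | starting material
2 | 3-(trimethylsilyl)prop-2-ynal | C[Si](C)(C)C#CC=O | starting material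
3 | (Z)-crotylpotassium | C/C=C\[CH2-].[K+] | intermediate
4 | potassium (Z)-crotyl(methoxy)diisopinocampheylborate | [K+].C/C=C\C[B-](OC)([C@H]1C[C@H]2C[C@@H]([C@@H]1C)C2(C)C)[C@H]1C[C@H]2C[C@@H]([C@@H]1C)C2(C)C | intermediate
5 | (Z)-crotyldiisopinocampheylborane, Ipc from (−)-α-pinene | C/C=C\CB([C@H]1C[C@H]2C[C@@H]([C@@H]1C)C2(C)C)[C@H]1C[C@H]2C[C@@H]([C@@H]1C)C2(C)C | intermediate
6 | diisopinocampheylborinate of alcohol 7 | C[Si](C)(C)C#C[C@H](OB([C@H]1C[C@H]2C[C@@H]([C@@H]1C)C2(C)C)[C@H]1C[C@H]2C[C@@H]([C@@H]1C)C2(C)C)[C@@H](C)C=C | intermediate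
7 | (3R,4S)-4-methyl-1-(trimethylsilyl)hex-5-en-1-yn-3-ol | C[Si](C)(C)C#C[C@H](O)[C@@H](C)C=C | intermediate
8 | [(3R,4S)-3-(benzyloxy)-4-methylhex-5-en-1-yn-1-yl]trimethylsilane | C[Si](C)(C)C#C[C@H](OCc1ccccc1)[C@@H](C)C=C | intermediate
9 | 9-[(3S,4R)-4-(benzyloxy)-3-methyl-6-(trimethylsilyl)hex-5-yn-1-yl]-9-borabicyclo[3.3.1]nonane | C[Si](C)(C)C#C[C@H](OCc1ccccc1)[C@@H](C)CCB1C2CCCC1CCC2 | intermediate
10 | (3S,4R)-4-(benzyloxy)-3-methyl-6-(trimethylsilyl)hex-5-yn-1-ol | C[Si](C)(C)C#C[C@H](OCc1ccccc1)[C@@H](C)CCO | intermediate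
11 | (3S,4R)-4-(benzyloxy)-3-methyl-6-(trimethylsilyl)hex-5-ynal | C[Si](C)(C)C#C[C@H](OCc1ccccc1)[C@@H](C)CC=O | intermediate
12 | (3S,4R)-4-(benzyloxy)-3-methyl-6-(trimethylsilyl)hex-5-ynoic acid | C[Si](C)(C)C#C[C@H](OCc1ccccc1)[C@@H](C)CC(=O)O | intermediate
13 | benzyl (3S,4R)-4-(benzyloxy)-3-methyl-6-(trimethylsilyl)hex-5-ynoate | C[Si](C)(C)C#C[C@H](OCc1ccccc1)[C@@H](C)CC(=O)OCc1ccccc1 | intermediate
14 | benzyl (3S,4R)-4-(benzyloxy)-6-bromo-3-methylhex-5-ynoate | BrC#C[C@H](OCc1ccccc1)[C@@H](C)CC(=O)OCc1ccccc1 | intermediate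
15 | benzyl (3S,4R)-4-(benzyloxy)-6-bromo-3-methyl-5,6-dioxohexanoate | O=C(Br)C(=O)[C@H](OCc1ccccc1)[C@@H](C)CC(=O)OCc1ccccc1 | intermediate
16 | 6-benzyl 1-methyl (3R,4S)-3-(benzyloxy)-4-methyl-2-oxohexanedioate | COC(=O)C(=O)[C@H](OCc1ccccc1)[C@@H](C)CC(=O)OCc1ccccc1 | intermediate
17 | O,C-bis(9-borabicyclo[3.3.1]nonan-9-yl) derivative of diol 18 | C[Si](C)(C)C#C[C@H](OB1C2CCCC1CCC2)[C@@H](C)CCB1C2CCCC1CCC2 | intermediate
18 | (3S,4R)-3-methyl-6-(trimethylsilyl)hex-5-yne-1,4-diol | C[Si](C)(C)C#C[C@H](O)[C@@H](C)CCO | intermediate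
19 | (4S,5R)-4-methyl-5-[(trimethylsilyl)ethynyl]oxolan-2-ol (anomers) | C[Si](C)(C)C#C[C@@H]1OC(O)C[C@@H]1C | intermediate
20 | (4S,5R)-4-methyl-5-[(trimethylsilyl)ethynyl]oxolan-2-one (cis) | C[Si](C)(C)C#C[C@@H]1OC(=O)C[C@@H]1C | intermediate
21 | (4S,5R)-5-(bromoethynyl)-4-methyloxolan-2-one | BrC#C[C@@H]1OC(=O)C[C@@H]1C | intermediate
22 | 2-[(2R,3S)-3-methyl-5-oxooxolan-2-yl]-2-oxoacetyl bromide | O=C(Br)C(=O)[C@@H]1OC(=O)C[C@@H]1C | intermediate
23 | methyl 2-[(2R,3S)-3-methyl-5-oxooxolan-2-yl]-2-oxoacetate | COC(=O)C(=O)[C@@H]1OC(=O)C[C@@H]1C | intermediate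
24 | 2′,6′-dihydroxyacetophenone | CC(=O)c1c(O)cccc1O | starting material
25 | 1-{2-hydroxy-6-[(4-methoxybenzyl)oxy]phenyl}ethan-1-one | CC(=O)c1c(O)cccc1OCc1ccc(OC)cc1 | intermediate
26 | 1-{2-hydroxy-3-iodo-6-[(4-methoxybenzyl)oxy]phenyl}ethan-1-one | CC(=O)c1c(O)c(I)ccc1OCc1ccc(OC)cc1 | intermediate
27 | 1-{2-(benzyloxy)-3-iodo-6-[(4-methoxybenzyl)oxy]phenyl}ethan-1-one | CC(=O)c1c(OCc2ccccc2)c(I)ccc1OCc1ccc(OC)cc1 | intermediate
28 | trimethylsilyl enol ether of 27 | C=C(O[Si](C)(C)C)c1c(OCc2ccccc2)c(I)ccc1OCc1ccc(OC)cc1 | intermediate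
29 | 2-bromo-1-{2-(benzyloxy)-3-iodo-6-[(4-methoxybenzyl)oxy]phenyl}ethan-1-one | BrCC(=O)c1c(OCc2ccccc2)c(I)ccc1OCc1ccc(OC)cc1 | intermediate
30 | (2-{2-(benzyloxy)-3-iodo-6-[(4-methoxybenzyl)oxy]phenyl}-2-oxoethyl)triphenylphosphonium bromide | [Br-].O=C(C[P+](c1ccccc1)(c1ccccc1)c1ccccc1)c1c(OCc2ccccc2)c(I)ccc1OCc1ccc(OC)cc1 | intermediate
31 | 1-{2-(benzyloxy)-3-iodo-6-[(4-methoxybenzyl)oxy]phenyl}-2-(triphenyl-λ5-phosphanylidene)ethan-1-one | O=C(C=P(c1ccccc1)(c1ccccc1)c1ccccc1)c1c(OCc2ccccc2)c(I)ccc1OCc1ccc(OC)cc1 | intermediate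
32 | 6-benzyl 1-methyl (2E,3R,4S)-3-(benzyloxy)-2-(2-{2-(benzyloxy)-3-iodo-6-[(4-methoxybenzyl)oxy]phenyl}-2-oxoethylidene)-4-methylhexanedioate | COC(=O)/C(=C/C(=O)c1c(OCc2ccccc2)c(I)ccc1OCc1ccc(OC)cc1)[C@H](OCc1ccccc1)[C@@H](C)CC(=O)OCc1ccccc1 | intermediate
33 | 6-benzyl 1-methyl (2E,3R,4S)-3-(benzyloxy)-2-{2-[2-(benzyloxy)-6-hydroxy-3-iodophenyl]-2-oxoethylidene}-4-methylhexanedioate | COC(=O)/C(=C/C(=O)c1c(OCc2ccccc2)c(I)ccc1O)[C@H](OCc1ccccc1)[C@@H](C)CC(=O)OCc1ccccc1 | intermediate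
34 | methyl (2S)-5-(benzyloxy)-2-[(1R,2S)-1,4-bis(benzyloxy)-2-methyl-4-oxobutyl]-6-iodo-4-oxochromane-2-carboxylate | COC(=O)[C@@]1([C@H](OCc2ccccc2)[C@@H](C)CC(=O)OCc2ccccc2)CC(=O)c2c(ccc(I)c2OCc2ccccc2)O1 | intermediate
35 | methyl (2E)-4-{2-(benzyloxy)-3-iodo-6-[(4-methoxybenzyl)oxy]phenyl}-2-[(2R,3S)-3-methyl-5-oxooxolan-2-yl]-4-oxobut-2-enoate | COC(=O)/C(=C/C(=O)c1c(OCc2ccccc2)c(I)ccc1OCc1ccc(OC)cc1)[C@@H]1OC(=O)C[C@@H]1C | intermediate
36 | methyl (2E)-4-[2-(benzyloxy)-6-hydroxy-3-iodophenyl]-2-[(2R,3S)-3-methyl-5-oxooxolan-2-yl]-4-oxobut-2-enoate | COC(=O)/C(=C/C(=O)c1c(OCc2ccccc2)c(I)ccc1O)[C@@H]1OC(=O)C[C@@H]1C | intermediate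
37 | methyl (2S)-5-(benzyloxy)-6-iodo-2-[(2R,3S)-3-methyl-5-oxooxolan-2-yl]-4-oxochromane-2-carboxylate | COC(=O)[C@@]1([C@@H]2OC(=O)C[C@@H]2C)CC(=O)c2c(ccc(I)c2OCc2ccccc2)O1 | intermediate
38 | methyl (2S)-5-(benzyloxy)-2-[(2R,3S)-3-methyl-5-oxooxolan-2-yl]-4-oxo-6-(4,4,5,5-tetramethyl-1,3,2-dioxaborolan-2-yl)chromane-2-carboxylate | COC(=O)[C@@]1([C@@H]2OC(=O)C[C@@H]2C)CC(=O)c2c(ccc(B3OC(C)(C)C(C)(C)O3)c2OCc2ccccc2)O1 | intermediate
39 | 6,6′-bichromanone: half A as in 34, half B as in 37, joined C6–C6′ in place of I and Bpin (four benzyl groups) | COC(=O)[C@@]1([C@H](OCc5ccccc5)[C@@H](C)CC(=O)OCc5ccccc5)CC(=O)c2c(ccc(-c3ccc4c(c3OCc5ccccc5)C(=O)C[C@@](C(=O)OC)([C@@H]3OC(=O)C[C@@H]3C)O4)c2OCc5ccccc5)O1 | intermediate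
40 | (3S,4R)-4-hydroxy-4-[(2S)-5-hydroxy-6-{(2S)-5-hydroxy-2-(methoxycarbonyl)-2-[(2R,3S)-3-methyl-5-oxooxolan-2-yl]-4-oxochroman-6-yl}-2-(methoxycarbonyl)-4-oxochroman-2-yl]-3-methylbutanoic acid | COC(=O)[C@@]1([C@H](O)[C@@H](C)CC(=O)O)CC(=O)c2c(ccc(-c3ccc4c(c3O)C(=O)C[C@@](C(=O)OC)([C@@H]3OC(=O)C[C@@H]3C)O4)c2O)O1 | target

## Step count and risks
Total step count: 23.
Longest linear sequence: 11 steps (1–7, 17, 18, 22, 23). The lactone branch (1, 8–11, 19–23) and the arene branch (12–16, 19–23) are 10 steps each.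

**Risk 1, step 18 (oxa-Michael on the flexible open-chain enone 33).**
- The facial bias at the new quaternary C2 rests on one acyclic stereocentre.
- The addition is reversible, so the 2S:2R ratio may be low.
- 5-exo attack at C3 could compete.

Fallback: set out from lactone iodide 37 and derive the open-chain half from it.
- Only the γ-lactone is saponified (LiOH 1.05 equiv, THF/H2O, 0 °C; the methyl ester on the quaternary carbon is inert). This gives lithium (3S,4R)-4-[(2S)-5-(benzyloxy)-6-iodo-2-(methoxycarbonyl)-4-oxochroman-2-yl]-4-hydroxy-3-methylbutanoate F4.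
- The crude salt is alkylated with BnBr in DMF to the hydroxy benzyl ester methyl (2S)-5-(benzyloxy)-2-[(1R,2S)-4-(benzyloxy)-1-hydroxy-2-methyl-4-oxobutyl]-6-iodo-4-oxochromane-2-carboxylate F5.
- F5 is silylated at once (TESOTf, 2,6-lutidine, −78 °C) to its triethylsilyl ether F6.
- F6 is coupled with 38 under the conditions of step 22 to the tribenzyl TES-protected bichromanone F7.
- H2, Pd/C in MeOH removes the three benzyl groups and the TES ether together, and the route is rejoined at 40.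

This fallback also bypasses steps 2–7 and 17.

**Risk 2, step 19 (Wittig on lactone keto ester 23).**
- The branched ketone may olefinate slowly.
- Its α-acyloxy carbinol centre can epimerise to the more stable trans-lactone.

Fallback: set out from 27 and attach the lactone to a preformed chromone.
- Claisen condensation with dimethyl oxalate (NaH, THF) gives methyl 4-{2-(benzyloxy)-3-iodo-6-[(4-methoxybenzyl)oxy]phenyl}-2,4-dioxobutanoate F1.
- TFA/anisole, then warming, removes PMB and cyclodehydrates to methyl 5-(benzyloxy)-6-iodo-4-oxo-4H-chromene-2-carboxylate F2.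
- A chiral N,N′-dioxide–Sc(OTf)3-catalysed direct vinylogous Michael addition of 4-methylfuran-2(5H)-one gives methyl (2S)-5-(benzyloxy)-6-iodo-2-[(2R)-3-methyl-5-oxo-2,5-dihydrofuran-2-yl]-4-oxochromane-2-carboxylate F3.
- CuH conjugate reduction (Stryker reagent, toluene) delivers hydride anti to the chromanone substituent and gives the cis-lactone, rejoining the route at 37.

This fallback bypasses steps 19 and 20.

**Risk 3, step 23 (final hydrogenolysis).**
- The hindered secondary benzyl ether is slow to cleave.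
- During a long reaction or work-up the γ-hydroxy acid can partly lactonise, which would give mixtures.

Fallback: set out from 39 and drive the lactonisation to completion on purpose.
- H2, Pd(OH)2/C, then CSA (cat.) in CH2Cl2 gives the easily purified C2-symmetric bis-lactone dimethyl (2S,2′S)-5,5′-dihydroxy-2,2′-bis[(2R,3S)-3-methyl-5-oxooxolan-2-yl]-4,4′-dioxo-6,6′-bichromane-2,2′-dicarboxylate F8.
- One of its two equivalent lactones is then opened (LiOH 3.1 equiv, counting both phenols, THF/H2O, 0 °C; quench into pH 5 buffer).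
- Unreacted F8 is recycled, and the route is rejoined at 40.

## Further compounds
F1 | step 19 | methyl 4-{2-(benzyloxy)-3-iodo-6-[(4-methoxybenzyl)oxy]phenyl}-2,4-dioxobutanoate | COC(=O)C(=O)CC(=O)c1c(OCc2ccccc2)c(I)ccc1OCc1ccc(OC)cc1
F2 | step 19 | methyl 5-(benzyloxy)-6-iodo-4-oxo-4H-chromene-2-carboxylate | COC(=O)c1cc(=O)c2c(o1)ccc(I)c2OCc1ccccc1
F3 | step 19 | methyl (2S)-5-(benzyloxy)-6-iodo-2-[(2R)-3-methyl-5-oxo-2,5-dihydrofuran-2-yl]-4-oxochromane-2-carboxylate | COC(=O)[C@@]1([C@@H]2OC(=O)C=C2C)CC(=O)c2c(ccc(I)c2OCc2ccccc2)O1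
F4 | step 18 | lithium (3S,4R)-4-[(2S)-5-(benzyloxy)-6-iodo-2-(methoxycarbonyl)-4-oxochroman-2-yl]-4-hydroxy-3-methylbutanoate | [Li+].COC(=O)[C@@]1([C@H](O)[C@@H](C)CC(=O)[O-])CC(=O)c2c(ccc(I)c2OCc2ccccc2)O1
F5 | step 18 | methyl (2S)-5-(benzyloxy)-2-[(1R,2S)-4-(benzyloxy)-1-hydroxy-2-methyl-4-oxobutyl]-6-iodo-4-oxochromane-2-carboxylate | COC(=O)[C@@]1([C@H](O)[C@@H](C)CC(=O)OCc2ccccc2)CC(=O)c2c(ccc(I)c2OCc2ccccc2)O1
F6 | step 18 | triethylsilyl ether of F5 | COC(=O)[C@@]1([C@H](O[Si](CC)(CC)CC)[C@@H](C)CC(=O)OCc2ccccc2)CC(=O)c2c(ccc(I)c2OCc2ccccc2)O1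
F7 | step 18 | tribenzyl TES-protected 6,6′-bichromanone | COC(=O)[C@@]1([C@H](O[Si](CC)(CC)CC)[C@@H](C)CC(=O)OCc5ccccc5)CC(=O)c2c(ccc(-c3ccc4c(c3OCc5ccccc5)C(=O)C[C@@](C(=O)OC)([C@@H]3OC(=O)C[C@@H]3C)O4)c2OCc5ccccc5)O1
F8 | step 23 | dimethyl (2S,2′S)-5,5′-dihydroxy-2,2′-bis[(2R,3S)-3-methyl-5-oxooxolan-2-yl]-4,4′-dioxo-6,6′-bichromane-2,2′-dicarboxylate | COC(=O)[C@@]1([C@@H]2OC(=O)C[C@@H]2C)CC(=O)c2c(ccc(-c3ccc4c(c3O)C(=O)C[C@@](C(=O)OC)([C@@H]3OC(=O)C[C@@H]3C)O4)c2O)O1
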